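**Plan**

- Retrosynthesis: the CH2OH arm on C3 of the oxolane is traced back to a formyl group and the C2–C3 ring bond is cut. C3, with its one-carbon branch between the aryl-bearing C2 and the benzyl-bearing C4, is what a 2-aryl-5-benzyl-3,4-epoxyoxane leaves when one epoxide carbon is pushed out of the six-membered ring as CHO.
- The epoxyoxane goes back to a 5,6-dihydro-2H-pyran (C3=C4 cut by metathesis). Its diene ether is cut at the benzylic C–O bond into a cinnamyl carbonate and a 2-benzylbut-3-en-1-ol, the latter from α-benzylation of a crotonyl imide.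
- Forward: alkylation and allylic etherification join the chain, ring-closing metathesis makes the pyran, an iodohydrin gives the epoxide, the pyran is contracted to the oxolane, and the aldehyde is reduced.
- Stereochemistry: oxolane C4 comes from the (R)-4-benzyloxazolidinone auxiliary and C2 from the chiral iridium catalyst. The epoxide face follows from trans opening of the iodonium ion, and C3 from inversion at the migration terminus, which leaves the formyl carbon on the epoxide face (all-cis).

Key step: step 9

Assumption: L is the binaphthol-derived N,N-bis(1-phenylethyl)phosphoramidite; both antipodes are available, and the one whose iridium allyl complex gives the (R)-configured benzylic ether is used.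

Pyran numbering in steps 7–9: O1, C2 (aryl), C3, C4, C5 (benzyl), C6.

**Step 1**
Reactants: 1 (R)-4-benzyl-1,3-oxazolidin-2-one; 2 (E)-but-2-enoyl chloride
Product: 3 (R)-4-benzyl-3-[(E)-but-2-enoyl]-1,3-oxazolidin-2-one
Conditions: n-BuLi, THF, −78 °C; then 2, −78 → 0 °C
Reagents that add atoms: none
Why: N-acylation of the lithiated oxazolidinone by the acid chloride is the standard entry to Evans imides and touches no stereocentre.

**Step 2**
Reactants: 3 (R)-4-benzyl-3-[(E)-but-2-enoyl]-1,3-oxazolidin-2-one; 4 3,4-dimethoxybenzyl bromide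
Product: 5 (R)-4-benzyl-3-[(2R)-2-(3,4-dimethoxybenzyl)but-3-enoyl]-1,3-oxazolidin-2-one
Conditions: NaN(SiMe3)2, THF, −78 °C; then 4, −78 → −40 °C; AcOH quench
Reagents that add atoms: none
Why: Evans alkylation of the chelated sodium Z-dienolate occurs at the α-carbon (deconjugative alkylation) on the face opposite the benzyl group of the auxiliary, which sets the (R)-centre that becomes C4 of the oxolane.

**Step 3**
Reactants: 5 (R)-4-benzyl-3-[(2R)-2-(3,4-dimethoxybenzyl)but-3-enoyl]-1,3-oxazolidin-2-one
Product: 6 (2R)-2-(3,4-dimethoxybenzyl)but-3-en-1-ol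
Conditions: LiBH4, MeOH (1 equiv), Et2O, 0 °C
Reagents that add atoms: none
Why: Reductive cleavage of the Evans imide by LiBH4 should release the primary alcohol and the auxiliary without moving the double bond into conjugation or epimerising the α-centre.

**Step 4**
Reactants: 7 methyl (E)-3-(3,4,5-trimethoxyphenyl)prop-2-enoate
Product: 8 (E)-3-(3,4,5-trimethoxyphenyl)prop-2-en-1-ol
Conditions: i-Bu2AlH, CH2Cl2, −78 → 0 °C; aq. KNaC4H4O6 work-up
Reagents that add atoms: none
Why: 1,2-Hydride reduction of the α,β-unsaturated ester with i-Bu2AlH gives the allylic alcohol and leaves the E-alkene untouched.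

**Step 5**
Reactants: 8 (E)-3-(3,4,5-trimethoxyphenyl)prop-2-en-1-ol
Product: 9 tert-butyl (E)-3-(3,4,5-trimethoxyphenyl)prop-2-en-1-yl carbonate
Conditions: Boc2O, n-Bu4NHSO4 (cat.), aq. NaOH, CH2Cl2, 0 °C → rt
Reagents that add atoms: di-tert-butyl dicarbonate, CC(C)(C)OC(=O)OC(=O)OC(C)(C)C
Why: O-acylation under phase-transfer conditions gives the linear allylic tert-butyl carbonate, a leaving group that ionises under iridium catalysis and is too hindered for attack at its carbonyl group.

**Step 6**
Reactants: 6 (2R)-2-(3,4-dimethoxybenzyl)but-3-en-1-ol; 9 tert-butyl (E)-3-(3,4,5-trimethoxyphenyl)prop-2-en-1-yl carbonate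
Product: 10 (2R)-2-(3,4-dimethoxybenzyl)but-3-en-1-yl (1R)-1-(3,4,5-trimethoxyphenyl)prop-2-en-1-yl ether
Conditions: 6, n-BuLi, THF, 0 °C; CuI; then 9, [Ir(cod)Cl]2 (cat.), L (cat.), THF, rt
Reagents that add atoms: none
Why: Iridium-catalysed asymmetric allylic etherification with the monovalent copper alkoxide of 6 should give the branched ether, the chiral phosphoramidite–iridium allyl complex fixing the (R)-configuration of the new benzylic centre independently of the remote centre of 6.

**Step 7**
Reactants: 10 (2R)-2-(3,4-dimethoxybenzyl)but-3-en-1-yl (1R)-1-(3,4,5-trimethoxyphenyl)prop-2-en-1-yl ether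
Product: 11 (2R,5R)-5-(3,4-dimethoxybenzyl)-2-(3,4,5-trimethoxyphenyl)-5,6-dihydro-2H-pyran (2,5-cis)
Conditions: second-generation Grubbs catalyst (cat.), CH2Cl2, 40 °C
Reagents that add atoms: none
Why: Ring-closing metathesis of the two monosubstituted alkenes closes the six-membered cyclic ether with loss of ethylene and touches neither stereocentre.

**Step 8**
Reactants: 11 (2R,5R)-5-(3,4-dimethoxybenzyl)-2-(3,4,5-trimethoxyphenyl)-5,6-dihydro-2H-pyran
Product: 13 (2S,3S,4S,5S)-5-(3,4-dimethoxybenzyl)-3,4-epoxy-2-(3,4,5-trimethoxyphenyl)oxane (syn-epoxide), via trans-iodohydrin 12 (not isolated)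
Conditions: N-iodosuccinimide, THF/H2O, 0 °C; then aq. Na2S2O3, K2CO3, MeOH, rt
Reagents that add atoms: water, O
Why: Epoxide formation through a halohydrin: the iodonium ion on the face away from the two cis substituents is opened trans by water at the carbon remote from the ring oxygen, and base-induced SN2 closure of iodohydrin 12 then places the epoxide oxygen on the face of aryl and benzyl, the face a peracid would avoid.

**Step 9**
Reactants: 13 (2S,3S,4S,5S)-5-(3,4-dimethoxybenzyl)-3,4-epoxy-2-(3,4,5-trimethoxyphenyl)oxane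
Product: 14 (2R,3S,4R)-4-(3,4-dimethoxybenzyl)-2-(3,4,5-trimethoxyphenyl)oxolane-3-carbaldehyde (all-cis)
Conditions: BF3·OEt2 (1.1 equiv), CH2Cl2, −78 °C; Et3N, −78 °C; cold aq. NaHCO3 work-up, crude product used at once
Reagents that add atoms: none
Why: BF3 bound to the epoxide oxygen weakens the C4–O bond, whose carbon is not deactivated by a β ring oxygen, and the benzylic, oxygen-bearing C2 migrates from C3 to C4 anti to the departing oxygen while C3 becomes the formyl carbon (Meinwald-type semipinacol rearrangement, closest to the Lewis-acid ring contraction of cyclohexene oxides to cyclopentanecarbaldehydes). The oxolane is closed by ring contraction, that is by the 1,2-carbon shift that makes the C2–C4 bond of the pyran (C2–C3 of the oxolane), not by C–O bond formation. The one new stereocentre, oxolane C3, results from inversion at the migration terminus, so the formyl carbon stays on the face the epoxide oxygen occupied and the syn-epoxide gives the all-cis aldehyde, while C2 migrates with retention and the benzyl-bearing carbon is untouched. The step needs carbon shift in preference to hydride shift (which would give the pyran-3-one), and this is secured by the ring-oxygen lone pair anti-periplanar to the C2–C3 bond and by the aryl group on the migrating carbon; the alternative cleavage of C3–O with shift of C5 converges on the same aldehyde. A halide-free Lewis acid is used because a halohydrin pathway would invert the terminus twice, and −78 °C with an amine quench should keep the α-centre of the β-alkoxy aldehyde from epimerising.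

**Step 10**
Reactants: 14 (2R,3S,4R)-4-(3,4-dimethoxybenzyl)-2-(3,4,5-trimethoxyphenyl)oxolane-3-carbaldehyde
Product: 15 [(2R,3R,4R)-4-(3,4-dimethoxybenzyl)-2-(3,4,5-trimethoxyphenyl)oxolan-3-yl]methanol (all-cis, the target)
Conditions: NaBH4, MeOH/CH2Cl2, −40 → 0 °C
Reagents that add atoms: none
Why: Borohydride reduction of the crude aldehyde is fast at low temperature, forms no stereocentre and removes the acidic α-hydrogen before the all-cis C3 centre can epimerise.

**Compound list**

1 | (R)-4-benzyl-1,3-oxazolidin-2-one | O=C1OC[C@@H](Cc2ccccc2)N1 | starting material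
2 | (E)-but-2-enoyl chloride | C/C=C/C(Cl)=O | starting material
3 | (R)-4-benzyl-3-[(E)-but-2-enoyl]-1,3-oxazolidin-2-one | C/C=C/C(=O)N1[C@H](Cc2ccccc2)COC1=O | intermediate
4 | 3,4-dimethoxybenzyl bromide | COc1ccc(CBr)cc1OC | starting material
5 | (R)-4-benzyl-3-[(2R)-2-(3,4-dimethoxybenzyl)but-3-enoyl]-1,3-oxazolidin-2-one | C=C[C@@H](Cc1ccc(OC)c(OC)c1)C(=O)N1[C@H](Cc2ccccc2)COC1=O | intermediate
6 | (2R)-2-(3,4-dimethoxybenzyl)but-3-en-1-ol | C=C[C@@H](Cc1ccc(OC)c(OC)c1)CO | intermediate
7 | methyl (E)-3-(3,4,5-trimethoxyphenyl)prop-2-enoate | COC(=O)/C=C/c1cc(OC)c(OC)c(OC)c1 | starting material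
8 | (E)-3-(3,4,5-trimethoxyphenyl)prop-2-en-1-ol | OC/C=C/c1cc(OC)c(OC)c(OC)c1 | intermediate
9 | tert-butyl (E)-3-(3,4,5-trimethoxyphenyl)prop-2-en-1-yl carbonate | CC(C)(C)OC(=O)OC/C=C/c1cc(OC)c(OC)c(OC)c1 | intermediate
10 | (2R)-2-(3,4-dimethoxybenzyl)but-3-en-1-yl (1R)-1-(3,4,5-trimethoxyphenyl)prop-2-en-1-yl ether | C=C[C@@H](Cc1ccc(OC)c(OC)c1)CO[C@@H](c1cc(OC)c(OC)c(OC)c1)C=C | intermediate
11 | (2R,5R)-5-(3,4-dimethoxybenzyl)-2-(3,4,5-trimethoxyphenyl)-5,6-dihydro-2H-pyran | O1[C@@H](c2cc(OC)c(OC)c(OC)c2)C=C[C@@H](Cc2ccc(OC)c(OC)c2)C1 | intermediate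
12 | (2S,3R,4S,5S)-5-(3,4-dimethoxybenzyl)-3-iodo-2-(3,4,5-trimethoxyphenyl)oxan-4-ol | O1[C@@H](c2cc(OC)c(OC)c(OC)c2)[C@H](I)[C@@H](O)[C@@H](Cc2ccc(OC)c(OC)c2)C1 | intermediate (not isolated)
13 | (2S,3S,4S,5S)-5-(3,4-dimethoxybenzyl)-3,4-epoxy-2-(3,4,5-trimethoxyphenyl)oxane, epoxide syn to both substituents | O1[C@@H](c2cc(OC)c(OC)c(OC)c2)[C@H]2O[C@H]2[C@@H](Cc2ccc(OC)c(OC)c2)C1 | intermediate
14 | (2R,3S,4R)-4-(3,4-dimethoxybenzyl)-2-(3,4,5-trimethoxyphenyl)oxolane-3-carbaldehyde | O1[C@@H](c2cc(OC)c(OC)c(OC)c2)[C@@H](C=O)[C@@H](Cc2ccc(OC)c(OC)c2)C1 | intermediate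
15 | [(2R,3R,4R)-4-(3,4-dimethoxybenzyl)-2-(3,4,5-trimethoxyphenyl)oxolan-3-yl]methanol | COc1ccc(C[C@H]2CO[C@@H](c3cc(OC)c(OC)c(OC)c3)[C@H]2CO)cc1OC | target

**Step count**

Total: 10 steps. Longest linear sequence: 8 steps (1, 2, 3, 6, 7, 8, 9, 10).

**Steps most likely to fail**

Step 9. A 1,2-hydride shift may compete with the carbon shift. Ionisation may also run stepwise through an oxocarbenium/enolate pair that recloses without stereochemical memory, or fluoride may capture the opened epoxide. The fallback runs the shift through a halohydrin salt, in which only the ring bond can be anti-periplanar to the leaving group. It sets out from dihydropyran 11. m-Chloroperbenzoic acid (NaHCO3, CH2Cl2, 0 °C) should epoxidise the face away from the two substituents and give the anti-epoxide (2S,3R,4R,5S)-5-(3,4-dimethoxybenzyl)-3,4-epoxy-2-(3,4,5-trimethoxyphenyl)oxane F1. MgBr2·OEt2 in toluene should open it trans to the bromohydrin magnesium alkoxide F2, with bromide at C4 on the substituent face. In its diequatorial conformer the C2–C3 bond is anti to the carbon–bromine bond, and on warming it should contract to aldehyde 14, where the route is rejoined. The two inversions at C4 put the formyl group on the same face as in step 9. Peracid epoxidation and halide-mediated ring contraction of six-membered-ring epoxides are both known reaction types.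

Step 8. The iodonium ion may be opened on the wrong face, or the electron-rich arenes may be iodinated. The fallback brings the oxygen to the hindered face by SN2 inversion of a peracid-derived epoxide. It sets out from dihydropyran 11 and again passes through the anti-epoxide F1, made with m-chloroperbenzoic acid as above. Benzoate (PhCO2H, PhCO2Cs, DMF, 80 °C) would open it trans to the hydroxy benzoate F3. The free hydroxyl would be mesylated (MsCl, Et3N, CH2Cl2, 0 °C) to the mesylate F4. K2CO3 in MeOH would then cleave the benzoate, and the liberated alkoxide would displace the mesylate with inversion to give syn-epoxide 13.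

Step 6. The copper alkoxide may attack the carbonate carbonyl, the linear ether may form, or the catalyst may fail to control the benzylic centre next to the stereocentre of 6. The fallback makes the two stereocentres separately and joins them by a Williamson etherification. It sets out from alcohol 6. 3,4,5-Trimethoxybenzaldehyde and CH2=CHMgBr (THF, 0 °C) give racemic 1-(3,4,5-trimethoxyphenyl)prop-2-en-1-ol F5. Acylative kinetic resolution with immobilised Candida antarctica lipase B and vinyl acetate should acylate the (R)-enantiomer to the acetate F6, which is separated from the unreacted (S)-alcohol. Methanolysis (K2CO3, MeOH) gives the (R)-alcohol F7. Alcohol 6 is converted into the triflate F8 (Tf2O, 2,6-lutidine, CH2Cl2, −78 °C), which alkylates the sodium alkoxide of F7 (NaH, THF, −20 → 0 °C) to give diene ether 10.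

**Further compounds**

F1 | step 9 | (2S,3R,4R,5S)-5-(3,4-dimethoxybenzyl)-3,4-epoxy-2-(3,4,5-trimethoxyphenyl)oxane, epoxide anti to both substituents | O1[C@@H](c2cc(OC)c(OC)c(OC)c2)[C@@H]2O[C@@H]2[C@@H](Cc2ccc(OC)c(OC)c2)C1
F2 | step 9 | bromomagnesium alkoxide of (2S,3S,4S,5S)-4-bromo-5-(3,4-dimethoxybenzyl)-2-(3,4,5-trimethoxyphenyl)oxan-3-ol | O1[C@@H](c2cc(OC)c(OC)c(OC)c2)[C@H](O[Mg]Br)[C@@H](Br)[C@@H](Cc2ccc(OC)c(OC)c2)C1
F3 | step 8 | (2S,3R,4S,5S)-5-(3,4-dimethoxybenzyl)-3-hydroxy-2-(3,4,5-trimethoxyphenyl)oxan-4-yl benzoate | O1[C@@H](c2cc(OC)c(OC)c(OC)c2)[C@H](O)[C@@H](OC(=O)c2ccccc2)[C@@H](Cc2ccc(OC)c(OC)c2)C1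
F4 | step 8 | (2S,3R,4S,5S)-5-(3,4-dimethoxybenzyl)-3-(methylsulfonyloxy)-2-(3,4,5-trimethoxyphenyl)oxan-4-yl benzoate | O1[C@@H](c2cc(OC)c(OC)c(OC)c2)[C@H](OS(C)(=O)=O)[C@@H](OC(=O)c2ccccc2)[C@@H](Cc2ccc(OC)c(OC)c2)C1
F5 | step 6 | racemic 1-(3,4,5-trimethoxyphenyl)prop-2-en-1-ol | C=CC(O)c1cc(OC)c(OC)c(OC)c1
F6 | step 6 | (1R)-1-(3,4,5-trimethoxyphenyl)prop-2-en-1-yl acetate | CC(=O)O[C@@H](c1cc(OC)c(OC)c(OC)c1)C=C
F7 | step 6 | (1R)-1-(3,4,5-trimethoxyphenyl)prop-2-en-1-ol | O[C@@H](c1cc(OC)c(OC)c(OC)c1)C=C
F8 | step 6 | (2R)-2-(3,4-dimethoxybenzyl)but-3-en-1-yl trifluoromethanesulfonate | C=C[C@@H](Cc1ccc(OC)c(OC)c1)COS(=O)(=O)C(F)(F)F
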